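The oxolane of olivil is cut at O1–C5 and at C3–C4, the bond to the fully substituted carbinol carbon C4. This splits the lignan into two C6–C3 halves of equal size: an (S)-1-arylallyl alcohol (O1, C2, C3 and the future hydroxymethyl carbon) and an arylmethyl diazomethyl ketone (C5, C4 and the benzyl arm). In one flask, rhodium-carbenoid O–H insertion joins O1 to C5, and samarium diiodide then converts the C4 ketone into a ketyl that closes 5-exo onto the vinyl group; dioxygen oxidises the resulting alkylsamarium to the CH2OH. The step exploits the 3-oxahex-5-enyl ketyl hidden in the ring: the C4 hydroxyl anti to CH2OH on C3, the C2 aryl trans to it.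

Key step: step 4

Remark: the oxolane is numbered O1, C2 (aryl-bearing), C3 (bearing the exocyclic hydroxymethyl carbon, called C9), C4 (tertiary carbinol) and C5 (ring CH2); in this numbering the target is (2S,3R,4S), and both phenols are carried as benzyl ethers until the last step.

Step 1
Reactants: 1 4-(benzyloxy)-3-methoxybenzaldehyde
Product: 2 rac-1-[4-(benzyloxy)-3-methoxyphenyl]prop-2-en-1-ol
Conditions: CH2=CHMgBr (1.2 equiv), THF, −78 to 0 °C; aqueous work-up
Reagents that add atoms: vinylmagnesium bromide C=C[Mg]Br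
Why: Grignard 1,2-addition to the aldehyde installs C3 and C9 as a vinyl group; the carbinol center C2 is formed racemic and is resolved in step 2.

Step 2
Reactants: 2 rac-1-[4-(benzyloxy)-3-methoxyphenyl]prop-2-en-1-ol
Product: 3 (S)-1-[4-(benzyloxy)-3-methoxyphenyl]prop-2-en-1-ol
Conditions: Candida antarctica lipase B (immobilised), vinyl acetate, MTBE, 30 °C, stopped just past half conversion; chromatography on Et3N-deactivated silica
Reagents that add atoms: none
Why: Lipase-catalysed kinetic resolution by transesterification should acylate the (R)-enantiomer (aryl as the large group, vinyl as the medium group), so that the unreacted (S)-alcohol carries the C2 configuration of the target.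

Step 3
Reactants: 4 [4-(benzyloxy)-3-methoxyphenyl]acetic acid
Product: 6 1-[4-(benzyloxy)-3-methoxyphenyl]-3-diazopropan-2-one, via acid chloride 5 (not isolated)
Conditions: (COCl)2 (1.2 equiv), DMF (cat.), CH2Cl2, 0 °C to rt; evaporation; then CH2N2 (3 equiv), Et2O, 0 °C
Reagents that add atoms: diazomethane C=[N+]=[N-]
Why: Acylation of diazomethane by the acid chloride (first stage of the Arndt–Eistert sequence) should give the diazomethyl ketone, the excess diazomethane taking up the HCl so that no chloromethyl ketone forms; no stereocenter is involved.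

Step 4
Reactants: 3 (S)-1-[4-(benzyloxy)-3-methoxyphenyl]prop-2-en-1-ol; 6 1-[4-(benzyloxy)-3-methoxyphenyl]-3-diazopropan-2-one
Product: 9 (3S,4R,5S)-5-[4-(benzyloxy)-3-methoxyphenyl]-3-{[4-(benzyloxy)-3-methoxyphenyl]methyl}-4-(hydroxymethyl)oxolan-3-ol, via allyloxy ketone 7 (not isolated), via alkylsamarium alkoxide 8 (not isolated)
Conditions: Rh2(OAc)4 (1 mol %), PhMe, 25 °C, 6 (1.2 equiv) added slowly to 3; then transfer into SmI2 (2.5 equiv), HMPA (10 equiv), THF, 0 °C to rt; then dry O2, −78 °C to rt; aqueous work-up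
Reagents that add atoms: dioxygen O=O
Why: Dirhodium-carbenoid O–H insertion (oxonium ylide, then proton shift) is far faster with a free alcohol than cyclopropanation of the vinyl group, so slow addition of 6 to 3 should give ether 7 with C2 untouched and O1–C5 formed. Samarium diiodide with HMPA then reduces the ketone to a ketyl that adds to the vinyl group by 5-exo-trig radical cyclisation (C3–C4 formed); the closest known reaction type is the ketyl–olefin cyclisation of unactivated δ,ε-unsaturated ketones with interception of the alkylsamarium by an electrophile, here oxidation of the primary alkylsamarium 8 by O2 to the alkoxide. In the chair-like transition state the C2 aryl group lies pseudo-equatorial, which places C9 trans to it and should set C3 as R. The samarium-bound ketyl oxygen turns away from the alkene for steric and dipolar reasons, so the C4 hydroxyl should end trans and the arylmethyl group cis to the new CH2 group, which sets C4 as S. The step needs ring closure to outrun reductive cleavage of the α-alkoxy C5–O1 bond, which the absence of a proton source until the ring is closed should secure, and it needs chemoselective insertion, which the low stationary concentration of carbenoid should secure.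

Step 5
Reactants: 9 (3S,4R,5S)-5-[4-(benzyloxy)-3-methoxyphenyl]-3-{[4-(benzyloxy)-3-methoxyphenyl]methyl}-4-(hydroxymethyl)oxolan-3-ol
Product: 10 (3S,4R,5S)-5-(4-hydroxy-3-methoxyphenyl)-3-[(4-hydroxy-3-methoxyphenyl)methyl]-4-(hydroxymethyl)oxolan-3-ol (olivil, CNP0209194.1)
Conditions: H2 (1 atm), 10% Pd/C, EtOAc, rt
Reagents that add atoms: none
Why: Hydrogenolysis of the two aryl benzyl ethers under neutral conditions at atmospheric pressure should be complete well before the cyclic benzylic C2–O1 bond is attacked, and no stereocenter is touched.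

Compound list
1 | 4-(benzyloxy)-3-methoxybenzaldehyde | COc1cc(C=O)ccc1OCc1ccccc1 | starting material
2 | rac-1-[4-(benzyloxy)-3-methoxyphenyl]prop-2-en-1-ol | C=CC(O)c1ccc(OCc2ccccc2)c(OC)c1 | intermediate
3 | (S)-1-[4-(benzyloxy)-3-methoxyphenyl]prop-2-en-1-ol | C=C[C@H](O)c1ccc(OCc2ccccc2)c(OC)c1 | intermediate
4 | [4-(benzyloxy)-3-methoxyphenyl]acetic acid | COc1cc(CC(=O)O)ccc1OCc1ccccc1 | starting material
5 | [4-(benzyloxy)-3-methoxyphenyl]acetyl chloride (not isolated) | COc1cc(CC(=O)Cl)ccc1OCc1ccccc1 | intermediate
6 | 1-[4-(benzyloxy)-3-methoxyphenyl]-3-diazopropan-2-one | COc1cc(CC(=O)C=[N+]=[N-])ccc1OCc1ccccc1 | intermediate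
7 | 1-[4-(benzyloxy)-3-methoxyphenyl]-3-({(1S)-1-[4-(benzyloxy)-3-methoxyphenyl]prop-2-en-1-yl}oxy)propan-2-one (not isolated) | COc1cc(CC(=O)CO[C@H](c2ccc(OCc3ccccc3)c(OC)c2)C=C)ccc1OCc1ccccc1 | intermediate
8 | bis(diiodosamarium) species of the closed oxolane: diiodosamarium alkoxide at the C4 oxygen and diiodosamarium alkyl at C9, (2S,3R,4S) ring configuration (not isolated) | COc1cc(C[C@@]2(O[Sm](I)I)CO[C@H](c3ccc(OCc4ccccc4)c(OC)c3)[C@H]2C[Sm](I)I)ccc1OCc1ccccc1 | intermediate
9 | (3S,4R,5S)-5-[4-(benzyloxy)-3-methoxyphenyl]-3-{[4-(benzyloxy)-3-methoxyphenyl]methyl}-4-(hydroxymethyl)oxolan-3-ol | COc1cc(C[C@@]2(O)CO[C@H](c3ccc(OCc4ccccc4)c(OC)c3)[C@H]2CO)ccc1OCc1ccccc1 | intermediate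
10 | (3S,4R,5S)-5-(4-hydroxy-3-methoxyphenyl)-3-[(4-hydroxy-3-methoxyphenyl)methyl]-4-(hydroxymethyl)oxolan-3-ol (olivil) | COc1cc(C[C@@]2(O)CO[C@H](c3ccc(O)c(OC)c3)[C@H]2CO)ccc1O | target

Total step count: 5. Longest linear sequence: 4 steps (steps 1, 2, 4 and 5).

Steps most likely to fail

Step 4. What may go wrong: the ketyl may undergo reductive cleavage of its α-alkoxy C5–O1 bond before it closes onto the unactivated vinyl group, the alkylsamarium may be protonated instead of oxygenated, or the facial preference in the ring closure may be lower than expected. The fallback sets out from 3 and comes back at 9; it activates the alkene and brings the oxygen in through boron. Cross-metathesis of 3 with vinylboronic acid pinacol ester (second-generation Hoveyda–Grubbs catalyst, CH2Cl2, 40 °C) should give (S,E)-1-[4-(benzyloxy)-3-methoxyphenyl]-3-(4,4,5,5-tetramethyl-1,3,2-dioxaborolan-2-yl)prop-2-en-1-ol F1. O–H insertion with 6 (Rh2(OAc)4, PhMe) should give the isolated boryl-substituted allyloxy ketone F2. SmI2 with t-BuOH in THF at −78 °C should close the ring by ketyl addition to the boron-substituted alkene, whose α-boryl radical is stabilised, and protonation should give the C9 pinacol boronate of the oxolane F3. NaBO3·4H2O in THF/H2O should then oxidise C–B to C–OH with retention and give 9.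

Step 3. What may go wrong: loss of HCl from the arylacetyl chloride to a ketene and its dimers, decomposition of the diazoketone on handling, or, in step 4, attack of the derived carbenoid on its own electron-rich ring in competition with O–H insertion. The fallback sets out from 3 and comes back at 7; it makes the C5–O1 bond by epoxide opening, without a diazo compound. Purchased 1-(benzyloxy)-2-methoxy-4-(prop-2-en-1-yl)benzene F4 is epoxidised (mCPBA, NaHCO3, CH2Cl2, 0 °C) to 2-{[4-(benzyloxy)-3-methoxyphenyl]methyl}oxirane F5. The sodium alkoxide of 3 (NaH, DMF, 50 °C) should open F5 at its CH2 terminus and give 1-[4-(benzyloxy)-3-methoxyphenyl]-3-({(1S)-1-[4-(benzyloxy)-3-methoxyphenyl]prop-2-en-1-yl}oxy)propan-2-ol F6 as a mixture of carbinol epimers. Dess–Martin periodinane (NaHCO3, CH2Cl2) should give ketone 7, which is then isolated and submitted to the SmI2/HMPA and O2 stages of step 4.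

Step 2. What may go wrong: incomplete discrimination of the enantiomers by the enzyme, or allylic transposition of the electron-rich 1-arylallyl alcohol to the conjugated primary alcohol during the long contact with the support and on silica. The fallback sets out from 1 and comes back at 3; it sets the carbinol center by catalytic asymmetric alkynylation and half-reduces the alkyne. Addition of trimethylsilylacetylene to 1 (Me2Zn, ProPhenol ligand in the enantiomeric form that leads to the (R)-carbinol, PhMe, 4 °C) should give (R)-1-[4-(benzyloxy)-3-methoxyphenyl]-3-(trimethylsilyl)prop-2-yn-1-ol F7. K2CO3 in MeOH should give (S)-1-[4-(benzyloxy)-3-methoxyphenyl]prop-2-yn-1-ol F8; the descriptor changes only because the silyl group is lost. H2 (1 atm) over Pd/CaCO3 poisoned with Pb(OAc)2 and quinoline in EtOAc should stop at the alkene 3.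

Further compounds
F1 | step 4 | (S,E)-1-[4-(benzyloxy)-3-methoxyphenyl]-3-(4,4,5,5-tetramethyl-1,3,2-dioxaborolan-2-yl)prop-2-en-1-ol | O[C@H](c1ccc(OCc2ccccc2)c(OC)c1)/C=C/B1OC(C)(C)C(C)(C)O1
F2 | step 4 | 1-[4-(benzyloxy)-3-methoxyphenyl]-3-({(1S,2E)-1-[4-(benzyloxy)-3-methoxyphenyl]-3-(4,4,5,5-tetramethyl-1,3,2-dioxaborolan-2-yl)prop-2-en-1-yl}oxy)propan-2-one | COc1cc(CC(=O)CO[C@H](c2ccc(OCc3ccccc3)c(OC)c2)/C=C/B2OC(C)(C)C(C)(C)O2)ccc1OCc1ccccc1
F3 | step 4 | (3S,4R,5S)-5-[4-(benzyloxy)-3-methoxyphenyl]-3-{[4-(benzyloxy)-3-methoxyphenyl]methyl}-4-[(4,4,5,5-tetramethyl-1,3,2-dioxaborolan-2-yl)methyl]oxolan-3-ol | COc1cc(C[C@@]2(O)CO[C@H](c3ccc(OCc4ccccc4)c(OC)c3)[C@H]2CB2OC(C)(C)C(C)(C)O2)ccc1OCc1ccccc1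
F4 | step 3 | 1-(benzyloxy)-2-methoxy-4-(prop-2-en-1-yl)benzene (purchased) | C=CCc1ccc(OCc2ccccc2)c(OC)c1
F5 | step 3 | 2-{[4-(benzyloxy)-3-methoxyphenyl]methyl}oxirane (racemic) | COc1cc(CC2CO2)ccc1OCc1ccccc1
F6 | step 3 | 1-[4-(benzyloxy)-3-methoxyphenyl]-3-({(1S)-1-[4-(benzyloxy)-3-methoxyphenyl]prop-2-en-1-yl}oxy)propan-2-ol (both carbinol epimers) | COc1cc(CC(O)CO[C@H](c2ccc(OCc3ccccc3)c(OC)c2)C=C)ccc1OCc1ccccc1
F7 | step 2 | (R)-1-[4-(benzyloxy)-3-methoxyphenyl]-3-(trimethylsilyl)prop-2-yn-1-ol | C[Si](C)(C)C#C[C@H](O)c1ccc(OCc2ccccc2)c(OC)c1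
F8 | step 2 | (S)-1-[4-(benzyloxy)-3-methoxyphenyl]prop-2-yn-1-ol | C#C[C@H](O)c1ccc(OCc2ccccc2)c(OC)c1
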